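**Remark on the chemistry:** the target has one stereocentre, the carbinol carbon of the 2-hydroxy-3-methylbut-3-enyl chain on the indole C7; the SMILES defines it as (R). Everything else is achiral.

## Retrosynthetic overview

1. Target 19 ← bis(indolyl)dichloroquinone 18 by exchange of the two quinone C–Cl groups for C–OMe with NaOMe; the chlorines block C2 and C5 during the coupling and then serve as leaving groups.
2. 18 ← indolylquinone 8 + unprotected indole 16 by an anodic dehydrogenative C–H/C–H coupling: indole C3 adds to the quinone, the anode returns the resulting hydroquinone to the quinone level, and H2 at the cathode is the only by-product.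
3. Enabling feature: the single unsubstituted carbon C6–H of the cyclohexa-2,5-diene-1,4-dione ring of 8 (β-carbon of the C4(=O)–C5(Cl)=C6 enone, para to the indolyl-bearing C3), facing the free C3–H of the pyrrole ring of 16, together with the reversible hydroquinone/quinone pair of that six-membered ring, which lets an electrode remove the two hydrogens.
4. 8 ← 2,5-dichloro-1,4-benzoquinone + 2-(1,1-dimethylallyl)indole 5. 16 ← 7-bromoindole by Boc protection, linear Negishi prenylation, Shi epoxidation (sets R), epoxide-to-allylic-alcohol isomerisation and Boc removal.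
5. Ring formation: only the pyrrole ring of indole 5 is built (Madelung closure from o-toluidine); the benzoquinone ring and the second indole are bought.

Key step: step 9

## Route

**Step 1**
Reactants: 1 2,2-dimethylbut-3-enoic acid; 2 2-methylaniline (o-toluidine)
Product: 4 N-(2-methylphenyl)-2,2-dimethylbut-3-enamide, via 2,2-dimethylbut-3-enoyl chloride 3 (not isolated)
Conditions: (COCl)2, N,N-dimethylformamide (cat.), CH2Cl2, 0 °C to rt, concentrate; then 2, Et3N, CH2Cl2, 0 °C to rt
Reagents that add atoms: none
Why: Acid chloride formation followed by N-acylation of the aniline (Schotten–Baumann-type amide synthesis); the quaternary α-carbon cannot enolise, so the hindered acyl chloride should acylate cleanly.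

**Step 2**
Reactants: 4 N-(2-methylphenyl)-2,2-dimethylbut-3-enamide
Product: 5 2-(2-methylbut-3-en-2-yl)-1H-indole
Conditions: n-BuLi (3 equiv), THF, −20 °C to rt; aq. NH4Cl
Reagents that add atoms: none
Why: Madelung indole synthesis in its low-temperature organolithium variant: N,C-dilithiation (amide N–H and benzylic CH3), attack of the benzylic carbanion on the amidate carbon and loss of LiOH should give the 2-tert-alkylindole, as known for the analogous pivalanilide.

**Step 3**
Reactants: 5 2-(2-methylbut-3-en-2-yl)-1H-indole; 6 2,5-dichloro-1,4-benzoquinone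
Product: 8 2,5-dichloro-3-[2-(2-methylbut-3-en-2-yl)-1H-indol-3-yl]cyclohexa-2,5-diene-1,4-dione, via indolylhydroquinone 7 (not isolated)
Conditions: 6 (2.5 equiv), conc. HCl (cat.), THF, rt, Ar
Reagents that add atoms: none
Why: Acid-promoted Friedel–Crafts-type conjugate addition of indole C3 to an unsubstituted quinone carbon, known for hindered 2-substituted indoles with this quinone, gives hydroquinone 7, which the excess of 6 should dehydrogenate in the flask to the isolable quinone 8.

**Step 4**
Reactants: 9 7-bromo-1H-indole
Product: 10 tert-butyl 7-bromo-1H-indole-1-carboxylate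
Conditions: Boc2O, 4-(dimethylamino)pyridine (cat.), MeCN, rt
Reagents that add atoms: di-tert-butyl dicarbonate, CC(C)(C)OC(=O)OC(=O)OC(C)(C)C
Why: Nucleophilic catalysis of N-acylation (carbamate protection); the Boc group removes the acidic N–H before the organozinc step and makes the indole C2=C3 bond electron-poor before the dioxirane oxidation.

**Step 5**
Reactants: 10 tert-butyl 7-bromo-1H-indole-1-carboxylate; 11 1-bromo-3-methylbut-2-ene (prenyl bromide)
Product: 13 tert-butyl 7-(3-methylbut-2-en-1-yl)-1H-indole-1-carboxylate, via prenylzinc bromide 12 (not isolated)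
Conditions: 11, Zn dust, LiCl, THF, 0 °C; then 10, Pd(OAc)2 (2 mol%), 2-dicyclohexylphosphino-2',6'-bis(dimethylamino)biphenyl (CPhos, 4 mol%), THF, rt
Reagents that add atoms: none
Why: Negishi coupling: oxidative addition of the C–Br bond to zerovalent palladium, transmetalation with the allylic zinc reagent and reductive elimination at the unsubstituted allyl terminus, for which this bulky biarylphosphine is known to give the linear prenyl arene.

**Step 6**
Reactants: 13 tert-butyl 7-(3-methylbut-2-en-1-yl)-1H-indole-1-carboxylate
Product: 14 tert-butyl 7-{[(2R)-3,3-dimethyloxiran-2-yl]methyl}-1H-indole-1-carboxylate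
Conditions: Shi ketone from D-fructose (1,2:4,5-di-O-isopropylidene-β-D-erythro-2,3-hexodiulo-2,6-pyranose, 30 mol%), KHSO5 (as Oxone), K2CO3, n-Bu4NHSO4 (cat.), MeCN/CH2(OMe)2, aq. Na2B4O7/Na2EDTA buffer (pH about 10.5), 0 °C
Reagents that add atoms: potassium peroxymonosulfate, [K+].[O-]S(=O)(=O)OO
Why: Shi asymmetric epoxidation: the chiral dioxirane transfers oxygen through a spiro transition state, and for trisubstituted alkenes of the type RCH2–CH=CMe2 the D-fructose-derived ketone should deliver the (R) epoxide; the electron-rich prenyl alkene should react well ahead of the N-Boc indole.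

**Step 7**
Reactants: 14 tert-butyl 7-{[(2R)-3,3-dimethyloxiran-2-yl]methyl}-1H-indole-1-carboxylate
Product: 15 tert-butyl 7-[(2R)-2-hydroxy-3-methylbut-3-en-1-yl]-1H-indole-1-carboxylate
Conditions: Et2Al(TMP) (from 2,2,6,6-tetramethylpiperidine, n-BuLi and Et2AlCl), toluene, 0 °C; aq. KNaC4H4O6 work-up
Reagents that add atoms: none
Why: Aluminium amide-mediated isomerisation of a trisubstituted epoxide to an allylic alcohol: the aluminium binds the epoxide oxygen and the hindered amide removes a proton from the methyl group cis to the ring hydrogen in a syn elimination that breaks the tertiary C–O bond, so the C–O bond at the stereocentre is untouched and (R) is retained.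

**Step 8**
Reactants: 15 tert-butyl 7-[(2R)-2-hydroxy-3-methylbut-3-en-1-yl]-1H-indole-1-carboxylate
Product: 16 (2R)-1-(1H-indol-7-yl)-3-methylbut-3-en-2-ol
Conditions: K2CO3, MeOH, 60 °C
Reagents that add atoms: none
Why: Methanolysis of an N-acyl-type indole carbamate (the indolide is a good leaving group), a base-mediated Boc removal that avoids acid near the allylic alcohol.

**Step 9**
Reactants: 8 2,5-dichloro-3-[2-(2-methylbut-3-en-2-yl)-1H-indol-3-yl]cyclohexa-2,5-diene-1,4-dione; 16 (2R)-1-(1H-indol-7-yl)-3-methylbut-3-en-2-ol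
Product: 18 2,5-dichloro-3-{7-[(2R)-2-hydroxy-3-methylbut-3-en-1-yl]-1H-indol-3-yl}-6-[2-(2-methylbut-3-en-2-yl)-1H-indol-3-yl]cyclohexa-2,5-diene-1,4-dione, via bis(indolyl)hydroquinone 17 (not isolated)
Conditions: divided cell (glass frit), reticulated vitreous carbon anode, Pt cathode, LiClO4 (0.1 M), NaOAc (2.5 equiv), MeCN/AcOH 4:1 in both chambers, 8 (1.05 equiv) and 16 in the anode chamber, anode potential held at the wave of hydroquinone 17 and below the indole waves (fixed by cyclic voltammetry beforehand; expected between +0.6 and +0.8 V vs Ag/AgCl), rt, Ar, about 2.2 F/mol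
Reagents that add atoms: none
Why: The free C3 of indole 16, its most nucleophilic position, adds to C6 of quinone 8, the β-carbon of the C4(=O)–C5(Cl)=C6 enone, in an AcOH-assisted Friedel–Crafts-type conjugate addition, and tautomerisation gives hydroquinone 17. Hydroquinone 17 then gives up two electrons and two protons at the carbon anode, well below the potential at which an indole is oxidised, to give the fully substituted quinone 18 while protons are reduced to H2 at the cathode, so the net event is a dehydrogenative C–H/C–H coupling in which the anode takes the place of a sacrificial second equivalent of quinone or of DDQ. The closest known reaction type is the anodic synthesis of indol-3-yl quinones from dihydroxybenzenes and indoles (an addition–oxidation sequence at the electrode), backed by the acid-promoted addition of indoles to 2,5-dichloro-1,4-benzoquinones followed by chemical reoxidation. No ring is closed and no stereocentre is made; the (R) carbinol of 16 is not touched. The selectivity needed is oxidation of the hydroquinone in front of two indole rings, a free allylic alcohol and the alkenes, which the potential gap and the controlled anode potential should secure, and site selectivity on the quinone, secured because C6 is its only C–H carbon and the C–Cl carbons are not substituted by a neutral indole in buffered acid. The divided cell keeps 8 and 18 away from the cathode, and the acetate buffer takes up the protons released at the anode so that the allylic alcohol and the 1,1-dimethylallyl group do not meet strong acid.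

**Step 10**
Reactants: 18 2,5-dichloro-3-{7-[(2R)-2-hydroxy-3-methylbut-3-en-1-yl]-1H-indol-3-yl}-6-[2-(2-methylbut-3-en-2-yl)-1H-indol-3-yl]cyclohexa-2,5-diene-1,4-dione
Product: 19 2,5-dimethoxy-3-{7-[(2R)-2-hydroxy-3-methylbut-3-en-1-yl]-1H-indol-3-yl}-6-[2-(2-methylbut-3-en-2-yl)-1H-indol-3-yl]cyclohexa-2,5-diene-1,4-dione (the target)
Conditions: NaOMe (6 equiv), dry MeOH/THF, 0 °C to rt, Ar
Reagents that add atoms: sodium methoxide, [Na+].[O-]C
Why: Two addition–elimination (vinylogous acyl substitution) events at the quinone C–Cl carbons, each β to a carbonyl, the reactivity that underlies the alkaline hydrolysis of 2,5-dihalo-3,6-diarylquinones; dry methoxide should stop at the bis(methyl ether) and leaves the alcohol, the alkenes and the stereocentre alone.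

## Compound list

1 | 2,2-dimethylbut-3-enoic acid | C=CC(C)(C)C(=O)O | starting material
2 | 2-methylaniline (o-toluidine) | Cc1ccccc1N | starting material
3 | 2,2-dimethylbut-3-enoyl chloride | C=CC(C)(C)C(=O)Cl | intermediate (not isolated)
4 | N-(2-methylphenyl)-2,2-dimethylbut-3-enamide | C=CC(C)(C)C(=O)Nc1ccccc1C | intermediate
5 | 2-(2-methylbut-3-en-2-yl)-1H-indole | C=CC(C)(C)c1cc2ccccc2[nH]1 | intermediate
6 | 2,5-dichloro-1,4-benzoquinone | O=C1C=C(Cl)C(=O)C=C1Cl | starting material
7 | 2,5-dichloro-3-[2-(2-methylbut-3-en-2-yl)-1H-indol-3-yl]benzene-1,4-diol | C=CC(C)(C)c1[nH]c2ccccc2c1-c1c(O)c(Cl)cc(O)c1Cl | intermediate (not isolated)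
8 | 2,5-dichloro-3-[2-(2-methylbut-3-en-2-yl)-1H-indol-3-yl]cyclohexa-2,5-diene-1,4-dione | C=CC(C)(C)c1[nH]c2ccccc2c1C1=C(Cl)C(=O)C=C(Cl)C1=O | intermediate
9 | 7-bromo-1H-indole | Brc1cccc2cc[nH]c12 | starting material
10 | tert-butyl 7-bromo-1H-indole-1-carboxylate | CC(C)(C)OC(=O)n1ccc2cccc(Br)c21 | intermediate
11 | 1-bromo-3-methylbut-2-ene (prenyl bromide) | CC(C)=CCBr | starting material
12 | (3-methylbut-2-en-1-yl)zinc bromide | CC(C)=CC[Zn]Br | intermediate (not isolated)
13 | tert-butyl 7-(3-methylbut-2-en-1-yl)-1H-indole-1-carboxylate | CC(C)=CCc1cccc2ccn(C(=O)OC(C)(C)C)c12 | intermediate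
14 | tert-butyl 7-{[(2R)-3,3-dimethyloxiran-2-yl]methyl}-1H-indole-1-carboxylate | CC(C)(C)OC(=O)n1ccc2cccc(C[C@H]3OC3(C)C)c21 | intermediate
15 | tert-butyl 7-[(2R)-2-hydroxy-3-methylbut-3-en-1-yl]-1H-indole-1-carboxylate | CC(C)(C)OC(=O)n1ccc2cccc(C[C@@H](O)C(C)=C)c21 | intermediate
16 | (2R)-1-(1H-indol-7-yl)-3-methylbut-3-en-2-ol | c1c[nH]c2c(C[C@@H](O)C(=C)C)cccc12 | intermediate
17 | 2,5-dichloro-3-{7-[(2R)-2-hydroxy-3-methylbut-3-en-1-yl]-1H-indol-3-yl}-6-[2-(2-methylbut-3-en-2-yl)-1H-indol-3-yl]benzene-1,4-diol | C=CC(C)(C)c1[nH]c2ccccc2c1-c1c(O)c(Cl)c(-c2c[nH]c3c(C[C@@H](O)C(=C)C)cccc23)c(O)c1Cl | intermediate (not isolated)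
18 | 2,5-dichloro-3-{7-[(2R)-2-hydroxy-3-methylbut-3-en-1-yl]-1H-indol-3-yl}-6-[2-(2-methylbut-3-en-2-yl)-1H-indol-3-yl]cyclohexa-2,5-diene-1,4-dione | C=CC(C)(C)c1[nH]c2ccccc2c1C1=C(Cl)C(=O)C(c2c[nH]c3c(C[C@@H](O)C(=C)C)cccc23)=C(Cl)C1=O | intermediate
19 | 2,5-dimethoxy-3-{7-[(2R)-2-hydroxy-3-methylbut-3-en-1-yl]-1H-indol-3-yl}-6-[2-(2-methylbut-3-en-2-yl)-1H-indol-3-yl]cyclohexa-2,5-diene-1,4-dione | C=CC(C)(C)c1[nH]c2ccccc2c1C1=C(OC)C(=O)C(c2c[nH]c3c(C[C@@H](O)C(=C)C)cccc23)=C(OC)C1=O | target

## Count and risks

Total steps: 10 (steps 1–3 for the indolylquinone, steps 4–8 for the indole, steps 9–10 in common). Longest linear sequence: 7 steps (steps 4, 5, 6, 7, 8, 9, 10 from 7-bromoindole).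

The three steps most likely to fail:

**Step 9 (key step).** The conjugate addition at the crowded quinone carbon may be too slow in the weakly acidic buffered medium, indole 16 may be lost at the anode (oligomer film, electrode fouling), or quinone 8 may be consumed in other ways before it is trapped. The fallback replaces the oxidative coupling by a base-mediated vinylic substitution on a tetrahaloquinone, which needs no oxidation. It sets out from indole 5 and indole 16. Indole 5 is condensed with tetrabromo-1,4-benzoquinone (excess) and Cs2CO3 in MeCN at rt to give 2,3,5-tribromo-6-[2-(2-methylbut-3-en-2-yl)-1H-indol-3-yl]cyclohexa-2,5-diene-1,4-dione F1. F1 and 16 with Cs2CO3 in MeCN should then give 2,5-dibromo-3-{7-[(2R)-2-hydroxy-3-methylbut-3-en-1-yl]-1H-indol-3-yl}-6-[2-(2-methylbut-3-en-2-yl)-1H-indol-3-yl]cyclohexa-2,5-diene-1,4-dione F2; the second indole should enter para to the first, because the first indolyl group deactivates the carbonyl it is conjugated with. NaOMe in MeOH/THF, as in step 10, then exchanges both bromides, and the fallback comes back to the route at the target 19.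

**Step 7.** The aluminium amide may remove a benzylic proton instead of a methyl proton (leading to the conjugated tertiary alcohol), the Lewis acid may induce a hydride shift to a ketone, or the carbamate may be attacked. The fallback sets out from epoxide 14 and goes through hydrolysis and dehydration instead of isomerisation. Dilute HClO4 in THF/H2O at 0 °C should open the epoxide with water at the tertiary carbon, leaving the C–O bond of the stereocentre intact, to give tert-butyl 7-[(2R)-2,3-dihydroxy-3-methylbutyl]-1H-indole-1-carboxylate F3. Ac2O and pyridine should acetylate only the secondary hydroxyl to give (2R)-1-[1-(tert-butoxycarbonyl)-1H-indol-7-yl]-3-hydroxy-3-methylbutan-2-yl acetate F4. Burgess reagent in toluene at 50 °C should dehydrate the tertiary alcohol toward a methyl group to give (2R)-1-[1-(tert-butoxycarbonyl)-1H-indol-7-yl]-3-methylbut-3-en-2-yl acetate F5. K2CO3 in MeOH at 60 °C then removes the acetate and the Boc group together, and the fallback comes back to the route at indole 16.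

**Step 10.** Adventitious water may hydrolyse a C–Cl or C–OMe group to a hydroxyquinone, or the second substitution may stall because the first methoxy group deactivates the quinone. The fallback sets out from 18 and accepts full hydrolysis. NaOH in MeOH/H2O at reflux should give 2,5-dihydroxy-3-{7-[(2R)-2-hydroxy-3-methylbut-3-en-1-yl]-1H-indol-3-yl}-6-[2-(2-methylbut-3-en-2-yl)-1H-indol-3-yl]cyclohexa-2,5-diene-1,4-dione F6. TMSCHN2 in MeOH/toluene at 0 °C should then methylate only the two acidic vinylogous-acid hydroxyls, and the fallback comes back to the route at the target 19.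

## Further compounds

F1 | step 9 | 2,3,5-tribromo-6-[2-(2-methylbut-3-en-2-yl)-1H-indol-3-yl]cyclohexa-2,5-diene-1,4-dione | C=CC(C)(C)c1[nH]c2ccccc2c1C1=C(Br)C(=O)C(Br)=C(Br)C1=O
F2 | step 9 | 2,5-dibromo-3-{7-[(2R)-2-hydroxy-3-methylbut-3-en-1-yl]-1H-indol-3-yl}-6-[2-(2-methylbut-3-en-2-yl)-1H-indol-3-yl]cyclohexa-2,5-diene-1,4-dione | C=CC(C)(C)c1[nH]c2ccccc2c1C1=C(Br)C(=O)C(c2c[nH]c3c(C[C@@H](O)C(=C)C)cccc23)=C(Br)C1=O
F3 | step 7 | tert-butyl 7-[(2R)-2,3-dihydroxy-3-methylbutyl]-1H-indole-1-carboxylate | CC(C)(C)OC(=O)n1ccc2cccc(C[C@@H](O)C(C)(C)O)c21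
F4 | step 7 | (2R)-1-[1-(tert-butoxycarbonyl)-1H-indol-7-yl]-3-hydroxy-3-methylbutan-2-yl acetate | CC(C)(C)OC(=O)n1ccc2cccc(C[C@@H](OC(C)=O)C(C)(C)O)c21
F5 | step 7 | (2R)-1-[1-(tert-butoxycarbonyl)-1H-indol-7-yl]-3-methylbut-3-en-2-yl acetate | CC(C)(C)OC(=O)n1ccc2cccc(C[C@@H](OC(C)=O)C(C)=C)c21
F6 | step 10 | 2,5-dihydroxy-3-{7-[(2R)-2-hydroxy-3-methylbut-3-en-1-yl]-1H-indol-3-yl}-6-[2-(2-methylbut-3-en-2-yl)-1H-indol-3-yl]cyclohexa-2,5-diene-1,4-dione | C=CC(C)(C)c1[nH]c2ccccc2c1C1=C(O)C(=O)C(c2c[nH]c3c(C[C@@H](O)C(=C)C)cccc23)=C(O)C1=O
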